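## Retrosynthetic overview

- The target is a heliangolide. A ten-membered carbocycle (C1–C10) is fused along C6–C7 to an α-methylene-γ-lactone (O, C6, C7, C11, C12), and it carries a C1–C10 oxirane, a 2Z,4Z-diene and an 8β-ester. The ester C8–O bond is cut last, by Mitsunobu inversion of the 8α-alcohol with (2S,3R)-2,3-dimethyloxirane-2-carboxylic acid made from tiglic acid.
- The key disconnection is C6–C7. This one bond belongs to both the carbocycle and the lactone, and it is the bond the biosynthesis makes when farnesyl C1 closes onto C10. The route copies that closure with inverted polarity.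
- Enabling feature: C7 is the γ-end of the allyl unit C13–C11=C7, whose central carbon C11 bears the C12 ester, and C6 is the lactone carbinol carbon at the end of the Z,Z-diene. An acyclic 2-(bromomethyl)enoate/dienal therefore gives both rings, C6, C7 and the C11=C13 methylene in one flask, by allylchromium addition and lactonisation.
- The acyclic precursor is built from (R)-glycidol (C7–C9), acetylide (C10, C1), Me3Al (C14), an ethynyl unit (C2, C3), methyl acrylate (C11–C13) and (Z)-3-iodobut-2-en-1-ol (C4–C6, C15).
- Ring order: the C1–C10 oxirane (Shi epoxidation) and, separately, the side-chain oxirane (Sharpless epoxidation) come first. The carbocycle and the lactone then form together in the key step.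

Key step: step 13

Remark: germacrane numbering (C1–C15, C2′/C3′ for the side-chain oxirane) is used for every intermediate; the Morita–Baylis–Hillman adduct and the three compounds made from it are carried as mixtures of C7 epimers, so C7 is left undefined in their SMILES until step 12 removes this centre.

## Route

Step 1
Reactants: 1 (R)-glycidol
Product: 2 (S)-pent-4-yne-1,2-diol
Conditions: LiC≡CH·H2NCH2CH2NH2 (2.5 equiv), DMSO, 0 °C → rt; H2O
Reagents that add atoms: lithium acetylide–ethylenediamine complex [Li+].[C-]#C.NCCN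
Why: SN2 opening of the terminal oxirane carbon by acetylide (the Payne rearrangement of glycidol is degenerate) leaves the carbinol centre, the future C8, untouched, and only the CIP priorities change from R to S.

Step 2
Reactants: 2 (S)-pent-4-yne-1,2-diol
Product: 3 (S)-4,5-bis(triethylsilyloxy)pent-1-yne
Conditions: Et3SiCl, imidazole, CH2Cl2, 0 °C → rt
Reagents that add atoms: chlorotriethylsilane CC[Si](Cl)(CC)CC
Why: Standard silylation; triethylsilyl is chosen because the primary ether can later be oxidised directly, while the secondary one is non-chelating in step 13 and leaves under very mild fluoride conditions.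

Step 3
Reactants: 3 (S)-4,5-bis(triethylsilyloxy)pent-1-yne
Product: 5 (S,E)-4,5-bis(triethylsilyloxy)-1-iodo-2-methylpent-1-ene, via alkenyldimethylalane 4 (not isolated)
Conditions: Me3Al, Cp2ZrCl2 (20 mol %), CH2Cl2, 0 °C → rt; then I2, THF, −30 °C
Reagents that add atoms: trimethylaluminium C[Al](C)C; iodine [I][I]
Why: Negishi zirconium-catalysed carboalumination adds methyl and aluminium syn across the alkyne with methyl on the inner carbon, and iodinolysis with retention fixes the E geometry of C1=C10.

Step 4
Reactants: 5 (S,E)-4,5-bis(triethylsilyloxy)-1-iodo-2-methylpent-1-ene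
Product: 6 (S,E)-6,7-bis(triethylsilyloxy)-4-methylhept-3-en-1-yne
Conditions: HC≡CMgBr, ZnBr2, THF, 0 °C; then 5, Pd(PPh3)4 (5 mol %), rt
Reagents that add atoms: ethynylmagnesium bromide C#C[Mg]Br
Why: Negishi coupling of an alkenyl iodide with ethynylzinc bromide proceeds with retention of alkene geometry and gives the terminal enyne without a desilylation step.

Step 5
Reactants: 6 (S,E)-6,7-bis(triethylsilyloxy)-4-methylhept-3-en-1-yne
Product: 7 (2R,3R)-2-[(2S)-2,3-bis(triethylsilyloxy)propyl]-3-ethynyl-2-methyloxirane
Conditions: Shi ketone (1,2:4,5-di-O-isopropylidene-β-D-erythro-2,3-hexodiulo-2,6-pyranose, 30 mol %), Oxone (2KHSO5·KHSO4·K2SO4), K2CO3, Bu4NHSO4, MeCN/CH2(OMe)2/aq. Na2B4O7–Na2EDTA buffer, 0 °C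
Reagents that add atoms: potassium peroxymonosulfate [K+].[O-]S(=O)(=O)OO
Why: Shi asymmetric epoxidation of a conjugated enyne: the chiral dioxirane attacks the only alkene (the alkyne is inert) through the spiro transition state, so catalyst control sets C1 and C10 as R,R and the E geometry becomes the trans oxirane.

Step 6
Reactants: 7 (2R,3R)-2-[(2S)-2,3-bis(triethylsilyloxy)propyl]-3-ethynyl-2-methyloxirane
Product: 8 (2S)-3-[(2R,3R)-3-ethynyl-2-methyloxiran-2-yl]-2-(triethylsilyloxy)propanal
Conditions: (COCl)2, DMSO, CH2Cl2, −78 → −40 °C; Et3N, −78 → 0 °C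
Reagents that add atoms: none
Why: Under Swern conditions the activated sulfonium salt attacks the unhindered primary triethylsilyl ether directly (oxidative desilylation), the secondary silyl ether and the oxirane stay, and the low temperature guards the α-silyloxy centre C8.

Step 7
Reactants: 8 (2S)-3-[(2R,3R)-3-ethynyl-2-methyloxiran-2-yl]-2-(triethylsilyloxy)propanal; 9 methyl acrylate
Product: 10 methyl (4S)-5-[(2R,3R)-3-ethynyl-2-methyloxiran-2-yl]-3-hydroxy-2-methylidene-4-(triethylsilyloxy)pentanoate (C7 epimers)
Conditions: quinuclidine (50 mol %), MeOH, neat 9, rt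
Reagents that add atoms: none
Why: The Morita–Baylis–Hillman reaction of an activated α-silyloxy aldehyde installs C11–C13; the new carbinol centre C7 need not be controlled because step 12 removes it.

Step 8
Reactants: 11 but-2-yn-1-ol
Product: 13 (Z)-3-iodobut-2-en-1-ol, via cyclic sodium alkenylalanate 12 (not isolated)
Conditions: NaAlH2(OCH2CH2OMe)2, THF, 0 °C → rt; then I2, −78 → 0 °C
Reagents that add atoms: iodine [I][I]
Why: Hydroxyl-directed trans-hydroalumination places aluminium on C3 of the butynol in a five-membered alanate, and iodinolysis with retention gives the Z iodide that later becomes the Z C4=C5 alkene.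

Step 9
Reactants: 10 Morita–Baylis–Hillman adduct; 13 (Z)-3-iodobut-2-en-1-ol
Product: 14 methyl (4S)-3-hydroxy-5-{(2R,3R)-3-[(Z)-5-hydroxy-3-methylpent-3-en-1-ynyl]-2-methyloxiran-2-yl}-2-methylidene-4-(triethylsilyloxy)pentanoate
Conditions: Pd(PPh3)4 (5 mol %), CuI (10 mol %), Et3N, THF, rt, degassed
Reagents that add atoms: none
Why: Sonogashira coupling keeps the Z geometry of the iodide; oxidative addition of zerovalent palladium to the alkenyl iodide is faster than ionisation of the propargylic oxirane, and the tertiary amine base cannot add to the acrylate.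

Step 10
Reactants: 14 epoxy enynol
Product: 15 methyl (4S)-3-hydroxy-5-{(2R,3R)-3-[(1Z,3Z)-5-hydroxy-3-methylpenta-1,3-dienyl]-2-methyloxiran-2-yl}-2-methylidene-4-(triethylsilyloxy)pentanoate
Conditions: H2 (1 atm), Pd/CaCO3 poisoned with Pb(OAc)2 (Lindlar catalyst), quinoline, EtOAc, 0 °C, stopped after one equivalent of H2
Reagents that add atoms: none
Why: Lindlar semihydrogenation delivers both hydrogens syn to the alkyne, the most strongly adsorbed group, and sets the Z C2=C3 alkene; the enyne carbinol motif is the classical substrate type of this catalyst.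

Step 11
Reactants: 15 Z,Z-dienol
Product: 16 methyl (4S)-3-hydroxy-5-{(2R,3R)-2-methyl-3-[(1Z,3Z)-3-methyl-5-oxopenta-1,3-dienyl]oxiran-2-yl}-2-methylidene-4-(triethylsilyloxy)pentanoate
Conditions: MnO2 (activated, excess), CH2Cl2, 0 °C, dark
Reagents that add atoms: none
Why: MnO2 oxidises the electron-rich primary dienylic alcohol much faster than the electron-poor secondary allylic alcohol at C7, and the neutral heterogeneous medium keeps both Z alkenes and the acid-labile dienyl oxirane.

Step 12
Reactants: 16 Z,Z-dienal
Product: 17 methyl (2Z,4S)-2-(bromomethyl)-5-{(2R,3R)-2-methyl-3-[(1Z,3Z)-3-methyl-5-oxopenta-1,3-dienyl]oxiran-2-yl}-4-(triethylsilyloxy)pent-2-enoate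
Conditions: NBS, Me2S, CH2Cl2, −20 → 0 °C
Reagents that add atoms: N-bromosuccinimide O=C1CCC(=O)N1Br
Why: Corey–Kim-type activation of the Morita–Baylis–Hillman alcohol and SN2′ attack of bromide give the conjugated (Z)-2-(bromomethyl)enoate under neutral conditions, both C7 epimers converging on one compound.

Step 13
Reactants: 17 bromo ester dienal
Product: 20 1β,10α-epoxy-8α-(triethylsilyloxy)germacra-2Z,4Z,11(13)-trien-6α,12-olide, via allylchromium dichloride 18 (not isolated), via ring-closed chromium alkoxide 19 (not isolated)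
Conditions: CrCl2 (10 equiv), DMF, rt, 17 added by syringe pump to a final 2 mM; aqueous work-up
Reagents that add atoms: none
Why: CrCl2 reduces only the allylic C13–Br bond (two one-electron steps) to the σ-allyl species 18 of trivalent chromium, whose γ-carbon C7 adds to the C6 formyl group through a closed six-membered Zimmerman–Traxler array with transposition of the alkene to C11=C13, and the chromium alkoxide 19 then acylates itself on the C12 methyl ester. The closest known reaction type is the intramolecular Nozaki–Hiyama–Kishi 2-(alkoxycarbonyl)allylation with lactonisation in the flask, which is established for medium carbocycles, and here it is the polarity-inverted copy of the biosynthetic closure of farnesyl C1 onto C10. The carbocycle closes 10-exo-trig at the carbonyl carbon and the lactone closes 5-exo-trig at the ester carbonyl. C6 is controlled by the C1 oxirane centre: allylic 1,3-strain at both Z alkenes keeps H1 and the formyl hydrogen in the alkene planes, the 1R centre thereby fixes the twist of the diene, and the tether can bring C7 only to the Si face of the aldehyde (6R). C7 is controlled by C8: H8 eclipses the allyl plane, the C8–OSi bond stands anti to the forming bond (Felkin–Anh-type Hiyama addition) and C9 points outward, which should place H7 trans to both H6 and H8, that is the trans-fused lactone with an 8α-oxygen, and this is why C8 is carried as the S epimer until step 18. The step needs chemoselectivity for the bromide over enal, ester, oxirane and silyl ether, secured by the halophilic inner-sphere reduction and by the poor leaving-group quality of the bulky non-coordinating silyloxy group, and it needs ring closure to beat oligomerisation, secured by slow addition at 2 mM and by the two Z alkenes and the trans oxirane, which fold the chain so that C6 and C7 face each other.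

Step 14
Reactants: 20 8α-silyl ether
Product: 21 1β,10α-epoxy-8α-hydroxygermacra-2Z,4Z,11(13)-trien-6α,12-olide
Conditions: HF·pyridine, pyridine, THF, 0 °C
Reagents that add atoms: none
Why: Pyridine-buffered HF cleaves the secondary triethylsilyl ether quickly at 0 °C, conditions under which the lactone, the exocyclic methylene and the ring-held oxirane should persist.

Step 15
Reactants: 22 tiglic acid
Product: 23 (E)-2-methylbut-2-en-1-ol
Conditions: LiAlH4, Et2O, 0 °C → rt
Reagents that add atoms: none
Why: LiAlH4 reduces the acid in 1,2-fashion without touching the trisubstituted alkene, whose E geometry is kept.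

Step 16
Reactants: 23 (E)-2-methylbut-2-en-1-ol
Product: 24 [(2R,3R)-2,3-dimethyloxiran-2-yl]methanol
Conditions: Ti(OiPr)4 (10 mol %), D-(−)-diethyl tartrate (12 mol %), t-BuOOH, 4 Å MS, CH2Cl2, −20 °C
Reagents that add atoms: tert-butyl hydroperoxide CC(C)(C)OO
Why: Sharpless asymmetric epoxidation: the D-(−)-tartrate catalyst delivers oxygen to the face that gives the 2R,3R epoxy alcohol, and the E alkene geometry becomes the cis relation of the two methyl groups found in the target.

Step 17
Reactants: 24 [(2R,3R)-2,3-dimethyloxiran-2-yl]methanol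
Product: 26 (2S,3R)-2,3-dimethyloxirane-2-carboxylic acid, via epoxy aldehyde 25 (not isolated)
Conditions: TEMPO (10 mol %), PhI(OAc)2 (2.2 equiv), MeCN/H2O, rt
Reagents that add atoms: water O
Why: TEMPO/PhI(OAc)2 oxidation in aqueous acetonitrile goes through the aldehyde hydrate to the acid without opening the oxirane, and both stereocentres are untouched (C2′ becomes S by priority change only).

Step 18
Reactants: 21 8α-alcohol; 26 (2S,3R)-2,3-dimethyloxirane-2-carboxylic acid
Product: 27 CNP0122107.1
Conditions: PPh3, DIAD, toluene, 0 °C → rt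
Reagents that add atoms: none
Why: Mitsunobu esterification: the carboxylate of the fairly acidic glycidic acid displaces the C8 oxyphosphonium group by SN2 from the β-face, which inverts C8 from S to R and installs the ester in one operation, while oxiranes, diene and lactone are inert to PPh3/DIAD.

## Compound list

1 | (R)-glycidol | OC[C@@H]1CO1 | starting material
2 | (S)-pent-4-yne-1,2-diol | C#CC[C@H](O)CO | intermediate
3 | (S)-4,5-bis(triethylsilyloxy)pent-1-yne | C#CC[C@H](O[Si](CC)(CC)CC)CO[Si](CC)(CC)CC | intermediate
4 | (S,E)-[4,5-bis(triethylsilyloxy)-2-methylpent-1-enyl]dimethylalane (not isolated) | C[Al](C)/C=C(\C)C[C@H](O[Si](CC)(CC)CC)CO[Si](CC)(CC)CC | intermediate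
5 | (S,E)-4,5-bis(triethylsilyloxy)-1-iodo-2-methylpent-1-ene | I/C=C(\C)C[C@H](O[Si](CC)(CC)CC)CO[Si](CC)(CC)CC | intermediate
6 | (S,E)-6,7-bis(triethylsilyloxy)-4-methylhept-3-en-1-yne | C#C/C=C(\C)C[C@H](O[Si](CC)(CC)CC)CO[Si](CC)(CC)CC | intermediate
7 | (2R,3R)-2-[(2S)-2,3-bis(triethylsilyloxy)propyl]-3-ethynyl-2-methyloxirane | C#C[C@H]1O[C@]1(C)C[C@H](O[Si](CC)(CC)CC)CO[Si](CC)(CC)CC | intermediate
8 | (2S)-3-[(2R,3R)-3-ethynyl-2-methyloxiran-2-yl]-2-(triethylsilyloxy)propanal | C#C[C@H]1O[C@]1(C)C[C@H](O[Si](CC)(CC)CC)C=O | intermediate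
9 | methyl acrylate | C=CC(=O)OC | starting material
10 | Morita–Baylis–Hillman adduct, 1R,10R,8S, C7 epimers | C#C[C@H]1O[C@]1(C)C[C@H](O[Si](CC)(CC)CC)C(O)C(=C)C(=O)OC | intermediate
11 | but-2-yn-1-ol | CC#CCO | starting material
12 | cyclic sodium alkenylalanate from 11 (not isolated) | [Na+].CC1=CCO[Al-]1(OCCOC)OCCOC | intermediate
13 | (Z)-3-iodobut-2-en-1-ol | OC/C=C(C)\I | intermediate
14 | epoxy enynol, 4Z, 1R,10R,8S, C7 epimers | OC/C=C(C)\C#C[C@H]1O[C@]1(C)C[C@H](O[Si](CC)(CC)CC)C(O)C(=C)C(=O)OC | intermediate
15 | epoxy dienol, 2Z,4Z, 1R,10R,8S, C7 epimers | OC/C=C(C)\C=C/[C@H]1O[C@]1(C)C[C@H](O[Si](CC)(CC)CC)C(O)C(=C)C(=O)OC | intermediate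
16 | epoxy dienal, 2Z,4Z, 1R,10R,8S, C7 epimers | O=C/C=C(C)\C=C/[C@H]1O[C@]1(C)C[C@H](O[Si](CC)(CC)CC)C(O)C(=C)C(=O)OC | intermediate
17 | (Z)-2-(bromomethyl)enoate dienal, 1R,10R,8S | O=C/C=C(C)\C=C/[C@H]1O[C@]1(C)C[C@H](O[Si](CC)(CC)CC)/C=C(\CBr)C(=O)OC | intermediate
18 | allylchromium dichloride from 17 (not isolated) | O=C/C=C(C)\C=C/[C@H]1O[C@]1(C)C[C@H](O[Si](CC)(CC)CC)/C=C(\C[Cr](Cl)Cl)C(=O)OC | intermediate
19 | chromium alkoxide of the ten-membered hydroxy ester (not isolated) | Cl[Cr](Cl)O[C@@H]1/C=C(C)\C=C/[C@H]2O[C@]2(C)C[C@H](O[Si](CC)(CC)CC)[C@H]1C(=C)C(=O)OC | intermediate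
20 | 1β,10α-epoxy-8α-(triethylsilyloxy)germacra-2Z,4Z,11(13)-trien-6α,12-olide | C=C1C(=O)O[C@@H]2/C=C(C)\C=C/[C@H]3O[C@]3(C)C[C@H](O[Si](CC)(CC)CC)[C@@H]12 | intermediate
21 | 1β,10α-epoxy-8α-hydroxygermacra-2Z,4Z,11(13)-trien-6α,12-olide | C=C1C(=O)O[C@@H]2/C=C(C)\C=C/[C@H]3O[C@]3(C)C[C@H](O)[C@@H]12 | intermediate
22 | tiglic acid | C/C=C(\C)C(=O)O | starting material
23 | (E)-2-methylbut-2-en-1-ol | C/C=C(\C)CO | intermediate
24 | [(2R,3R)-2,3-dimethyloxiran-2-yl]methanol | OC[C@@]1(C)O[C@@H]1C | intermediate
25 | (2S,3R)-2,3-dimethyloxirane-2-carbaldehyde (not isolated) | O=C[C@@]1(C)O[C@@H]1C | intermediate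
26 | (2S,3R)-2,3-dimethyloxirane-2-carboxylic acid | OC(=O)[C@@]1(C)O[C@@H]1C | intermediate
27 | CNP0122107.1, 1β,10α-epoxy-8β-[(2S,3R)-2,3-epoxy-2-methylbutanoyloxy]germacra-2Z,4Z,11(13)-trien-6α,12-olide | C=C1C(=O)O[C@@H]2/C=C(C)\C=C/[C@H]3O[C@]3(C)C[C@@H](OC(=O)[C@@]3(C)O[C@@H]3C)[C@@H]12 | target

## Step count and risks

Total step count: 18. Longest linear sequence: 14 (steps 1–7, 9–14 and 18).

**Step 13.** Several processes may intervene:
- oligomerisation in place of ring closure;
- reductive 1,4-loss of the C8 silyloxy group from the allylchromium species;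
- opening of the dienyl oxirane by halide or by divalent chromium;
- addition through the wrong pairing of faces, which would give a cis-fused lactone.

The fallback keeps the same ring-closing bond but replaces reductive metalation by a preformed, redox-neutral nucleophile. It sets out from aldehyde 8. Trimethyl phosphonoacetate is alkylated with ICH2SiMe3 (NaH) to methyl 2-(dimethoxyphosphoryl)-3-(trimethylsilyl)propanoate F1. A Horner–Wadsworth–Emmons reaction of this phosphonate with 8 gives the β-(methoxycarbonyl)allylsilane F2. Sonogashira coupling with 13, Lindlar semihydrogenation and MnO2 oxidation, as in steps 9–11, lead through the allylsilane enynol F3 and the allylsilane dienol F4 to the allylsilane dienal F5. Fluoride (Bu4NF, THF, high dilution) then triggers an intramolecular Hosomi–Sakurai-type addition, lactonisation and loss of the silyl ether. The route is rejoined at 21.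

**Step 18.** The hindered ring carbinol may eliminate toward C9 or C7, may not be displaced at all, or may be acylated with retention through an acyloxyphosphonium pathway. The fallback inverts C8 by redox chemistry and then acylates with retention. It sets out from 21. Dess–Martin oxidation (NaHCO3 buffer) gives the 8-oxo lactone F6. Luche reduction (NaBH4, CeCl3·7H2O, MeOH, −78 °C) should deliver hydride from the open α-face, away from C6 and C11, and spare the methylene lactone, giving the 8β-alcohol F7. Yamaguchi esterification with 26 (2,4,6-trichlorobenzoyl chloride, Et3N, DMAP) comes back to the route at 27.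

**Step 10.** Over-reduction of the diene, hydrogenolysis of the allylic C1–O bond once the dienyl oxirane has formed, or saturation of the acrylate may compete with the semihydrogenation. The fallback builds the Z alkene by stereodefined cross-coupling instead of by reduction. It sets out from 10. Rhodium-catalysed trans-hydroboration of the terminal alkyne ([Rh(cod)Cl]2, P(iPr)3, Et3N, pinacolborane) gives the (Z)-alkenylboronate F8. A fast Suzuki–Miyaura coupling with 13 (Pd(PPh3)4, aq. K3PO4, THF, rt), with retention at both partners, comes back to the route at 15.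

## Further compounds

F1 | step 13 | methyl 2-(dimethoxyphosphoryl)-3-(trimethylsilyl)propanoate | COC(=O)C(C[Si](C)(C)C)P(=O)(OC)OC
F2 | step 13 | β-(methoxycarbonyl)allylsilane with terminal epoxy alkyne, 1R,10R,8S | C#C[C@H]1O[C@]1(C)C[C@H](O[Si](CC)(CC)CC)/C=C(\C[Si](C)(C)C)C(=O)OC
F3 | step 13 | allylsilane enynol, 4Z | OC/C=C(C)\C#C[C@H]1O[C@]1(C)C[C@H](O[Si](CC)(CC)CC)/C=C(\C[Si](C)(C)C)C(=O)OC
F4 | step 13 | allylsilane dienol, 2Z,4Z | OC/C=C(C)\C=C/[C@H]1O[C@]1(C)C[C@H](O[Si](CC)(CC)CC)/C=C(\C[Si](C)(C)C)C(=O)OC
F5 | step 13 | allylsilane dienal, 2Z,4Z | O=C/C=C(C)\C=C/[C@H]1O[C@]1(C)C[C@H](O[Si](CC)(CC)CC)/C=C(\C[Si](C)(C)C)C(=O)OC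
F6 | step 18 | 1β,10α-epoxy-8-oxogermacra-2Z,4Z,11(13)-trien-6α,12-olide | C=C1C(=O)O[C@@H]2/C=C(C)\C=C/[C@H]3O[C@]3(C)CC(=O)[C@@H]12
F7 | step 18 | 1β,10α-epoxy-8β-hydroxygermacra-2Z,4Z,11(13)-trien-6α,12-olide | C=C1C(=O)O[C@@H]2/C=C(C)\C=C/[C@H]3O[C@]3(C)C[C@@H](O)[C@@H]12
F8 | step 10 | (Z)-alkenyl pinacolboronate of 10, C7 epimers | CC1(C)OB(/C=C\[C@H]2O[C@]2(C)C[C@H](O[Si](CC)(CC)CC)C(O)C(=C)C(=O)OC)OC1(C)C
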